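**Retrosynthetic overview**

1. Locants: tetralone C1(=O)–C2–C3–C4(H)–C4a…C8a, naphthyl C1′ (on C4), 4′-OH, 8′-OMe; the target is (4S). The last step is hydrogenolysis of a catechol dibenzyl ether.
2. Key disconnection C3–C4, by polarity reversal. C4 becomes the exocyclic carbon of a 1,4-naphthoquinone methide and C3 a ketone homoenolate stored as a 1-arylcyclopropanol. Two features allow this: the free 4′-OH para to C1′ on the naphthalene ring (C4 can be raised to the quinone methide level), and the C1 carbonyl 1,3 to C3 (C1–C2–C3 can be folded into a cyclopropanol). Both side chains sit ortho on C4a/C8a of the catechol ring.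
3. The cyclopropanol comes from a 3-arylphthalide by Kulinkovich reaction (lactone C=O becomes C1; C2 and C3 come from EtMgBr).
4. The phthalide comes from dilithiated 2,3-bis(benzyloxy)-6-bromobenzoic acid and 8-methoxy-4-silyloxy-1-naphthaldehyde. The aldehyde is made from 1,5-dimethoxynaphthalene (Vilsmeier, para-selective demethylation, silylation), the acid from 1,2-bis(benzyloxy)-4-bromobenzene (LDA, CO2).
5. Ring order: both arenes are bought; a temporary lactone ring, then a temporary cyclopropane, then the six-membered carbocycle (C1–C2–C3–C4–C4a–C8a) closed last, with C4 set in that step.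

Key step: step 8

Assumption: the sense of induction of the chiral phosphoric acid in step 8 cannot be predicted with confidence; the TRIP enantiomer that favours the (4S)-product is meant, and would be identified by a first trial.

**Route**

Step 1
Reactants: 1 1,5-dimethoxynaphthalene
Product: 3 4,8-dimethoxynaphthalene-1-carbaldehyde, via aryl iminium salt 2 (not isolated)
Conditions: POCl3 (1.3 equiv), DMF, 90 °C; then ice–water
Reagents that add atoms: N,N-dimethylformamide CN(C)C=O; water O
Why: Vilsmeier–Haack formylation should occur para to one methoxy group (peri to the other), the two such positions being equivalent by symmetry, and stop at the deactivated mono-aldehyde.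

Step 2
Reactants: 3 4,8-dimethoxynaphthalene-1-carbaldehyde
Product: 4 4-hydroxy-8-methoxynaphthalene-1-carbaldehyde
Conditions: NaSEt (2.5 equiv), DMF, 100 °C; then 1 M HCl
Reagents that add atoms: none
Why: Nucleophilic (SN2) aryl methyl ether cleavage by thiolate is expected only at the 4-methoxy group, whose aryloxide is conjugated with the para-formyl group (vinylogous carboxylate) while the 8-methoxy group is not, and the naphthoxide formed resists a second cleavage.

Step 3
Reactants: 4 4-hydroxy-8-methoxynaphthalene-1-carbaldehyde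
Product: 5 8-methoxy-4-[(triisopropylsilyl)oxy]naphthalene-1-carbaldehyde
Conditions: TIPSCl, imidazole, DMF, rt
Reagents that add atoms: chlorotriisopropylsilane CC(C)[Si](Cl)(C(C)C)C(C)C
Why: Standard O-silylation of an acidic naphthol; the bulky TIPS ether is chosen to survive the organolithium and Grignard/titanium steps.

Step 4
Reactants: 6 1,2-bis(benzyloxy)-4-bromobenzene
Product: 8 2,3-bis(benzyloxy)-6-bromobenzoic acid, via aryllithium 7 (not isolated)
Conditions: LDA (1.1 equiv), THF, −78 °C; CO2, −78 °C → rt; 1 M HCl
Reagents that add atoms: carbon dioxide O=C=O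
Why: Directed ortho-lithiation at the most acidic C–H, flanked by bromine and benzyloxy (LDA at −78 °C avoids Br/Li exchange and aryne formation), followed by carboxylation.

Step 5
Reactants: 8 2,3-bis(benzyloxy)-6-bromobenzoic acid; 5 8-methoxy-4-[(triisopropylsilyl)oxy]naphthalene-1-carbaldehyde
Product: 11 rac-6,7-bis(benzyloxy)-3-{8-methoxy-4-[(triisopropylsilyl)oxy]naphthalen-1-yl}-2-benzofuran-1(3H)-one, via dilithiated benzoate 9 (not isolated), via hydroxy acid 10 (not isolated)
Conditions: n-BuLi (2.05 equiv), THF, −90 °C; then 5, −90 → 0 °C; 1 M HCl, then PhMe, 40 °C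
Reagents that add atoms: none
Why: Carboxylate formation and Br/Li exchange give the ortho-lithiated benzoate (Parham-type), which should add to the aldehyde, and acidification closes the γ-lactone; the new carbinol centre is racemic, which is harmless because it is erased in step 8.

Step 6
Reactants: 11 rac-6,7-bis(benzyloxy)-3-{8-methoxy-4-[(triisopropylsilyl)oxy]naphthalen-1-yl}-2-benzofuran-1(3H)-one
Product: 12 rac-1-[2,3-bis(benzyloxy)-6-(hydroxy{8-methoxy-4-[(triisopropylsilyl)oxy]naphthalen-1-yl}methyl)phenyl]cyclopropan-1-ol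
Conditions: EtMgBr (3.5 equiv), Ti(OiPr)4 (1.1 equiv), THF, 0 °C → rt; aq. NH4Cl
Reagents that add atoms: ethylmagnesium bromide CC[Mg]Br
Why: Kulinkovich cyclopropanation of a lactone: the titanacyclopropane from EtMgBr/Ti(OiPr)4 acts as a 1,2-dicarbanion on the lactone carbonyl, giving the cyclopropanol and freeing the benzylic alkoxide, while silyl and benzyl ethers are inert.

Step 7
Reactants: 12 rac-1-[2,3-bis(benzyloxy)-6-(hydroxy{8-methoxy-4-[(triisopropylsilyl)oxy]naphthalen-1-yl}methyl)phenyl]cyclopropan-1-ol
Product: 13 rac-1-{2,3-bis(benzyloxy)-6-[hydroxy(4-hydroxy-8-methoxynaphthalen-1-yl)methyl]phenyl}cyclopropan-1-ol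
Conditions: TBAF (1.1 equiv), AcOH (1.1 equiv), THF, 0 °C; crude product used at once
Reagents that add atoms: none
Why: Fluoride-induced cleavage of the aryl silyl ether, buffered with acetic acid so that neither the base-sensitive cyclopropanol nor the acid-sensitive p-hydroxybenzhydrol is touched.

Step 8
Reactants: 13 rac-1-{2,3-bis(benzyloxy)-6-[hydroxy(4-hydroxy-8-methoxynaphthalen-1-yl)methyl]phenyl}cyclopropan-1-ol
Product: 15 (4S)-7,8-bis(benzyloxy)-4-(4-hydroxy-8-methoxynaphthalen-1-yl)-3,4-dihydronaphthalen-1(2H)-one, via naphthoquinone methide 14 (not isolated)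
Conditions: the appropriate TRIP enantiomer (10 mol %), 5 Å MS, PhMe, 0 → 25 °C
Reagents that add atoms: none
Why: Proposed new method: the chiral phosphoric acid should dehydrate the 4-hydroxynaphthyl carbinol of 13 to the (E)-1,4-naphthoquinone methide 14 and stay hydrogen-bonded to its carbonyl oxygen, which makes C4 electrophilic, while the phosphoryl oxygen accepts the cyclopropanol O–H so that the strained C1–C3 σ bond (a ketone homoenolate, C3 with reversed polarity) attacks C4 and the C3–C4 bond, the C1 ketone and the aromatic naphthol arise together. The closest known reaction types are phosphoric acid-catalysed enantioselective 1,6-additions to p-quinone methides generated in situ from p-hydroxybenzyl alcohols and the acid-promoted cyclisation of cyclopropanols onto oxocarbenium ions (semipinacol-like ring opening); their merger, with a σ-bond nucleophile under enantiocontrol, is what is new. The one ring formed is the six-membered carbocycle C1–C2–C3–C4–C4a–C8a, closed in the 6-exo-trig mode onto the exocyclic C4=C1′ bond of the quinone methide, the ortho placement of the two side chains on C4a and C8a allowing no other ring size for C-attack. The only stereocentre, C4, is set by the catalyst: the phosphate bridges the cyclopropanol OH and the quinone methide oxygen inside its 3,3′-aryl pocket and so exposes one face of the planar C4, and because the carbinol centre of racemic 13 is erased in 14 the process is enantioconvergent. The step needs C-attack to win over O-attack of the cyclopropanol oxygen on C4 (a spiro-dihydroisobenzofuran) and over protonolytic opening to the ethyl ketone; the first is secured by the reversibility of the oxa-1,6-addition at the naphthol-stabilised benzylic position against the irreversible, strain-releasing C–C bond formation, the second by the weak acid in a dry non-protic medium, and the peri 8′-methoxy group holds the quinone methide in one geometry so that face selection translates into one enantiomer.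

Step 9
Reactants: 15 (4S)-7,8-bis(benzyloxy)-4-(4-hydroxy-8-methoxynaphthalen-1-yl)-3,4-dihydronaphthalen-1(2H)-one
Product: 16 (4S)-7,8-dihydroxy-4-(4-hydroxy-8-methoxynaphthalen-1-yl)-3,4-dihydronaphthalen-1(2H)-one
Conditions: H2 (1 atm), 10% Pd/C, EtOAc–MeOH, rt; work-up under argon
Reagents that add atoms: none
Why: Hydrogenolysis of the two benzyl ethers under neutral conditions should leave the hydrogen-bonded aryl ketone, the aryl methyl ether and the C4 stereocentre (no acidic C–H, no ionisable leaving group) untouched.

**Compound list**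

1 | 1,5-dimethoxynaphthalene | COc1cccc2c(OC)cccc12 | starting material
2 | N-[(4,8-dimethoxynaphthalen-1-yl)methylidene]-N-methylmethanaminium dichlorophosphate | COc1cccc2c(OC)ccc(C=[N+](C)C)c12.[O-]P(=O)(Cl)Cl | intermediate (not isolated)
3 | 4,8-dimethoxynaphthalene-1-carbaldehyde | COc1cccc2c(OC)ccc(C=O)c12 | intermediate
4 | 4-hydroxy-8-methoxynaphthalene-1-carbaldehyde | COc1cccc2c(O)ccc(C=O)c12 | intermediate
5 | 8-methoxy-4-[(triisopropylsilyl)oxy]naphthalene-1-carbaldehyde | COc1cccc2c(O[Si](C(C)C)(C(C)C)C(C)C)ccc(C=O)c12 | intermediate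
6 | 1,2-bis(benzyloxy)-4-bromobenzene | Brc1ccc(OCc2ccccc2)c(OCc2ccccc2)c1 | starting material
7 | [2,3-bis(benzyloxy)-6-bromophenyl]lithium | [Li]c1c(Br)ccc(OCc2ccccc2)c1OCc1ccccc1 | intermediate (not isolated)
8 | 2,3-bis(benzyloxy)-6-bromobenzoic acid | OC(=O)c1c(Br)ccc(OCc2ccccc2)c1OCc1ccccc1 | intermediate
9 | lithium 2,3-bis(benzyloxy)-6-lithiobenzoate | [Li]OC(=O)c1c([Li])ccc(OCc2ccccc2)c1OCc1ccccc1 | intermediate (not isolated)
10 | rac-2,3-bis(benzyloxy)-6-(hydroxy{8-methoxy-4-[(triisopropylsilyl)oxy]naphthalen-1-yl}methyl)benzoic acid | OC(=O)c1c(C(O)c2ccc(O[Si](C(C)C)(C(C)C)C(C)C)c3cccc(OC)c23)ccc(OCc2ccccc2)c1OCc1ccccc1 | intermediate (not isolated)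
11 | rac-6,7-bis(benzyloxy)-3-{8-methoxy-4-[(triisopropylsilyl)oxy]naphthalen-1-yl}-2-benzofuran-1(3H)-one | O=C1OC(c2ccc(O[Si](C(C)C)(C(C)C)C(C)C)c3cccc(OC)c23)c2ccc(OCc3ccccc3)c(OCc3ccccc3)c21 | intermediate
12 | rac-1-[2,3-bis(benzyloxy)-6-(hydroxy{8-methoxy-4-[(triisopropylsilyl)oxy]naphthalen-1-yl}methyl)phenyl]cyclopropan-1-ol | OC1(CC1)c1c(C(O)c2ccc(O[Si](C(C)C)(C(C)C)C(C)C)c3cccc(OC)c23)ccc(OCc2ccccc2)c1OCc1ccccc1 | intermediate
13 | rac-1-{2,3-bis(benzyloxy)-6-[hydroxy(4-hydroxy-8-methoxynaphthalen-1-yl)methyl]phenyl}cyclopropan-1-ol | OC1(CC1)c1c(C(O)c2ccc(O)c3cccc(OC)c23)ccc(OCc2ccccc2)c1OCc1ccccc1 | intermediate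
14 | (4E)-4-{[3,4-bis(benzyloxy)-2-(1-hydroxycyclopropyl)phenyl]methylidene}-5-methoxynaphthalen-1(4H)-one | OC1(CC1)c1c(/C=C2\C=CC(=O)c3cccc(OC)c32)ccc(OCc2ccccc2)c1OCc1ccccc1 | intermediate (not isolated)
15 | (4S)-7,8-bis(benzyloxy)-4-(4-hydroxy-8-methoxynaphthalen-1-yl)-3,4-dihydronaphthalen-1(2H)-one | COc1cccc2c(O)ccc([C@@H]3CCC(=O)c4c3ccc(OCc3ccccc3)c4OCc3ccccc3)c12 | intermediate
16 | (4S)-7,8-dihydroxy-4-(4-hydroxy-8-methoxynaphthalen-1-yl)-3,4-dihydronaphthalen-1(2H)-one | COc1cccc2c(O)ccc([C@@H]3CCC(=O)c4c3ccc(O)c4O)c12 | target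

**Step count and risks**

Total steps: 9. Longest linear sequence: 8 (steps 1, 2, 3, 5, 6, 7, 8, 9).

Steps most likely to fail:

1. Step 8 (proposed new method). What may go wrong: insufficient enantiofacial discrimination (a loosely organised ion pair or an uncatalysed background cyclisation), or σ-bond attack so slow that the reversible O-cyclisation and protonolysis of the cyclopropanol take over. Fallback with known chemistry, setting out from 12 and returning at 15: the Lewis-acid-promoted cyclisation of a cyclopropanol onto an oxocarbenium-type cation is applied to the silyl ether 12 (BF3·OEt2, CH2Cl2, −78 °C), whose p-silyloxynaphthyl carbinol ionises to a vinylogous oxocarbenium ion. This should give rac-7,8-bis(benzyloxy)-4-{8-methoxy-4-[(triisopropylsilyl)oxy]naphthalen-1-yl}-3,4-dihydronaphthalen-1(2H)-one F1. TBAF then gives rac-7,8-bis(benzyloxy)-4-(4-hydroxy-8-methoxynaphthalen-1-yl)-3,4-dihydronaphthalen-1(2H)-one F2. Acylation of the naphthol with (1S)-(−)-camphanic chloride (Et3N, DMAP, CH2Cl2) and separation of the diastereomers by chromatography or crystallisation gives 4-[(1S)-7,8-bis(benzyloxy)-4-oxo-1,2,3,4-tetrahydronaphthalen-1-yl]-5-methoxynaphthalen-1-yl (1S,4R)-camphanate F3, whose configuration would be confirmed crystallographically. K2CO3/MeOH then returns 15.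

2. Step 6. What may go wrong: failure of the titanacyclopropane to insert into the hindered lactone carbonyl flanked by the benzyloxy group, or deprotonation at the benzylic lactone C–H by the Grignard reagent. Fallback, setting out from 6 and returning at 12: aryllithium 7 (LDA, THF, −78 °C) is added to cyclopropanone generated in situ from 1-ethoxycyclopropan-1-ol and MeMgBr, to give 1-[2,3-bis(benzyloxy)-6-bromophenyl]cyclopropan-1-ol F4. Double lithiation of this compound (n-BuLi, 2.05 equiv, THF, −78 °C; O–Li formation and Br/Li exchange) and addition to aldehyde 5 should then give 12 directly, bypassing lactone 11 and the titanium chemistry.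

3. Step 5. What may go wrong: self-condensation or premature protonation of the dilithiated benzoate, or attack of residual butyllithium on the aldehyde or silyl ether. Fallback, setting out from 8 and returning at 11: esterification (MeI, K2CO3, DMF) gives methyl 2,3-bis(benzyloxy)-6-bromobenzoate F5. Nickel-catalysed reductive coupling–lactonisation of this o-bromobenzoate with aldehyde 5 (NiBr2(dppe) cat., Zn, THF, 75 °C) should then form phthalide 11 under neutral conditions without organolithium intermediates.

Further compounds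
F1 | step 8 | rac-7,8-bis(benzyloxy)-4-{8-methoxy-4-[(triisopropylsilyl)oxy]naphthalen-1-yl}-3,4-dihydronaphthalen-1(2H)-one | COc1cccc2c(O[Si](C(C)C)(C(C)C)C(C)C)ccc(C3CCC(=O)c4c3ccc(OCc3ccccc3)c4OCc3ccccc3)c12
F2 | step 8 | rac-7,8-bis(benzyloxy)-4-(4-hydroxy-8-methoxynaphthalen-1-yl)-3,4-dihydronaphthalen-1(2H)-one | COc1cccc2c(O)ccc(C3CCC(=O)c4c3ccc(OCc3ccccc3)c4OCc3ccccc3)c12
F3 | step 8 | 4-[(1S)-7,8-bis(benzyloxy)-4-oxo-1,2,3,4-tetrahydronaphthalen-1-yl]-5-methoxynaphthalen-1-yl (1S,4R)-camphanate | CC1(C)[C@@]2(C)CC[C@]1(C(=O)Oc1ccc([C@@H]3CCC(=O)c4c3ccc(OCc3ccccc3)c4OCc3ccccc3)c3c(OC)cccc13)OC2=O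
F4 | step 6 | 1-[2,3-bis(benzyloxy)-6-bromophenyl]cyclopropan-1-ol | OC1(CC1)c1c(Br)ccc(OCc2ccccc2)c1OCc1ccccc1
F5 | step 5 | methyl 2,3-bis(benzyloxy)-6-bromobenzoate | COC(=O)c1c(Br)ccc(OCc2ccccc2)c1OCc1ccccc1
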